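**Plan**
- Retrosynthesis: the three C–Br bonds are cut first (electrophilic substitution of 4-methylcatechol). The catechol is traced back to cis-4-methylcyclohex-4-ene-1,2-diol, and ring bonds C1–C6 and C2–C3 of the target are then cut by a retro-(4+2).
- Enabling feature: in the fully substituted benzene ring, the adjacent hydroxyl-bearing carbons C1/C2 are the two carbons of vinylene carbonate. The methyl-bearing C5 and its bromine-bearing neighbour C4 are the internal carbons of isoprene, whose termini become C6 and C3.
- Forward: the only ring is closed in step 1; carbonate removal, double alcohol oxidation with spontaneous aromatisation, and one exhaustive bromination follow.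
- The alkene left by the cycloaddition is the third double bond of the arene, so diol-to-dione oxidation lands exactly on the catechol oxidation level.
- Stereochemistry: the target is achiral; the two cis stereocentres set by the suprafacial cycloaddition are racemic and are erased on aromatisation.

Key step: step 1

Remark: the route is run in the racemic series; the SMILES of 3 and 4 show one enantiomer of the cis pair.

**Step 1**
Reactants: 1 isoprene; 2 vinylene carbonate
Product: 3 rac-cis-5-methyl-3a,4,7,7a-tetrahydro-1,3-benzodioxol-2-one
Conditions: 1 (3 equiv), 2,6-di-tert-butyl-4-methylphenol (1 mol %), toluene, steel autoclave, 170 °C, 16 h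
Reagents that add atoms: none
Why: The reaction is a concerted, thermally allowed suprafacial (4+2) cycloaddition (Diels–Alder) between s-cis isoprene and the ring alkene of vinylene carbonate, forming C3a–C4 and C7–C7a together. The closest known reaction type is the thermal Diels–Alder reaction of vinylene carbonate with simple 1,3-dienes such as buta-1,3-diene and 2,3-dimethylbuta-1,3-diene in a sealed vessel. The cyclohexene ring closes intermolecularly by cycloaddition, both sigma bonds joining the diene termini to the dienophile carbons in one step, and the dioxolanone ring already present in 2 ends up cis-fused. The stereocentres C3a and C7a are set cis because the dienophile geometry is locked in its five-membered ring and the addition is suprafacial; the product is racemic. No regiochemical or endo/exo selectivity is needed, since the dienophile is symmetric and the diene termini are unsubstituted; the only selectivity required is cycloaddition over isoprene dimerisation, which excess diene and the radical inhibitor should secure.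

**Step 2**
Reactants: 3 rac-cis-5-methyl-3a,4,7,7a-tetrahydro-1,3-benzodioxol-2-one
Product: 4 rac-cis-4-methylcyclohex-4-ene-1,2-diol
Conditions: K2CO3 (0.2 equiv), MeOH, 23 °C, 2 h
Reagents that add atoms: none
Why: Base-catalysed transesterification (methanolysis) of the five-membered cyclic carbonate should release the diol and dimethyl carbonate; no bond to either stereocentre is broken, so the cis relationship is carried over unchanged.

**Step 3**
Reactants: 4 rac-cis-4-methylcyclohex-4-ene-1,2-diol
Product: 6 4-methylbenzene-1,2-diol (4-methylcatechol), via 4-methylcyclohex-4-ene-1,2-dione 5 (not isolated)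
Conditions: DMSO (5 equiv), (CF3CO)2O (2.2 equiv), CH2Cl2, −78 °C, 1 h; Et3N (6 equiv), −78 → 0 °C, Ar; 1 M HCl quench
Reagents that add atoms: none
Why: A double Swern oxidation with trifluoroacetic anhydride-activated DMSO, a combination established for vicinal diols, should give enedione 5 without C–C cleavage, and amine-mediated enolisation of both carbonyls toward the flanking CH2 groups places three double bonds in the ring, so 5 should tautomerise irreversibly to the catechol with loss of both stereocentres.

**Step 4**
Reactants: 6 4-methylbenzene-1,2-diol
Product: 7 3,4,6-tribromo-5-methylbenzene-1,2-diol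
Conditions: Br2 (3.3 equiv), AcOH, 23 °C, dark; aq. NaHSO3 work-up
Reagents that add atoms: bromine, BrBr
Why: This is a threefold electrophilic aromatic bromination in which each of the three remaining ring positions is ortho or para to a hydroxyl group, so exhaustive substitution is expected as in the perbromination of catechol itself, no regiochemical choice remains once all three are filled, and the bisulfite work-up should return any o-quinone formed by adventitious oxidation to the catechol.

**Compound list**
1 | isoprene (2-methylbuta-1,3-diene) | C=CC(C)=C | starting material
2 | vinylene carbonate (1,3-dioxol-2-one) | O=C1OC=CO1 | starting material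
3 | rac-cis-5-methyl-3a,4,7,7a-tetrahydro-1,3-benzodioxol-2-one | CC1=CC[C@H]2OC(=O)O[C@H]2C1 | intermediate
4 | rac-cis-4-methylcyclohex-4-ene-1,2-diol | CC1=CC[C@H](O)[C@H](O)C1 | intermediate
5 | 4-methylcyclohex-4-ene-1,2-dione (formed in the flask in step 3) | CC1=CCC(=O)C(=O)C1 | intermediate
6 | 4-methylbenzene-1,2-diol (4-methylcatechol) | Cc1ccc(O)c(O)c1 | intermediate
7 | 3,4,6-tribromo-5-methylbenzene-1,2-diol | Cc1c(Br)c(O)c(O)c(Br)c1Br | target

**Step count**
Total steps: 4. Longest linear sequence: 4 steps (1 and 2 to 7).

**Steps most likely to fail**

Step 3. The oxidation may stop at the hydroxy ketone stage, which would then dehydrate to cresols. The freshly formed, electron-rich catechol may also be captured by residual electrophilic sulfonium species (ring methylthiomethylation) or be oxidised by air in the amine medium.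

The fallback sets out from 3 and comes back to the route at 7. It makes the ring unable to aromatise until base is added, so that oxidation and aromatisation are separated.
- Bromine (Br2, CH2Cl2, 0 °C) should add trans across the ring alkene of 3 to give trans-5,6-dibromo-5-methylhexahydro-1,3-benzodioxol-2-one F1. The ring fusion stays cis, a mixture of the two trans-dibromide diastereomers is acceptable, and one is drawn.
- Methanolysis as in step 2 should give 4,5-dibromo-4-methylcyclohexane-1,2-diol F2.
- A non-basic oxidant (2-iodoxybenzoic acid, DMSO, 23 °C) should take the saturated diol to trans-4,5-dibromo-4-methylcyclohexane-1,2-dione F3. Complete oxidation can be confirmed before any phenol exists.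
- Et3N in degassed CH2Cl2 should then expel one equivalent of HBr from a bromide beta to a carbonyl (E1cB), after which the ring tautomerises to 4-bromo-5-methylbenzene-1,2-diol F4.
- Two equivalents of Br2 in AcOH should fill the two positions ortho to the hydroxyls and give 7.

Step 1. Thermal dimerisation and polymerisation of isoprene may outrun cycloaddition to the weakly activated dienophile at the temperature it demands.

The fallback sets out from 1 and comes back to the route at 5, and hence 6. It keeps the same two ring bonds but uses a more electron-poor dienophile that already carries the dione oxidation level.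
- Commercial ethylene carbonate is perchlorinated (Cl2, hν) to 4,4,5,5-tetrachloro-1,3-dioxolan-2-one F5.
- Zinc dechlorination (Zn, Et2O, cat. DMF) should give 4,5-dichloro-1,3-dioxol-2-one F6.
- Its (4+2) cycloaddition with 1 (toluene, sealed tube, about 120 °C) should give rac-cis-3a,7a-dichloro-5-methyl-3a,4,7,7a-tetrahydro-1,3-benzodioxol-2-one F7.
- Hydrolysis in aqueous dioxane at 60 °C should unmask both carbonyls at once with loss of CO2 and HCl, giving enedione 5, which tautomerises to 6 as in step 3. Steps 2 and 3 are bypassed.

Step 4. Bromine may oxidise the catechol to the o-quinone, with follow-on ipso attack at the methyl-bearing carbon competing with the slow third substitution. Radical bromination of the benzylic methyl group is a further risk.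

The fallback sets out from 6 and comes back to the route at 7. It masks the hydroxyls so that no quinone can form.
- Both hydroxyls are methylated (MeI, K2CO3, acetone, reflux) to give 1,2-dimethoxy-4-methylbenzene F8.
- Excess Br2 with FeBr3 (5 mol %) in CH2Cl2 should substitute the three remaining positions and give 1,2,4-tribromo-5,6-dimethoxy-3-methylbenzene F9.
- BBr3 (CH2Cl2, −78 → 23 °C) should cleave both methyl ethers to 7.

**Further compounds**
F1 | step 3 | trans-5,6-dibromo-5-methylhexahydro-1,3-benzodioxol-2-one (cis-fused, one diastereomer shown) | C[C@]1(Br)C[C@H]2OC(=O)O[C@H]2C[C@@H]1Br
F2 | step 3 | 4,5-dibromo-4-methylcyclohexane-1,2-diol (cis-diol, trans-dibromide) | C[C@]1(Br)C[C@@H](O)[C@@H](O)C[C@@H]1Br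
F3 | step 3 | trans-4,5-dibromo-4-methylcyclohexane-1,2-dione | C[C@]1(Br)CC(=O)C(=O)C[C@@H]1Br
F4 | step 3 | 4-bromo-5-methylbenzene-1,2-diol | Cc1cc(O)c(O)cc1Br
F5 | step 1 | 4,4,5,5-tetrachloro-1,3-dioxolan-2-one | O=C1OC(Cl)(Cl)C(Cl)(Cl)O1
F6 | step 1 | 4,5-dichloro-1,3-dioxol-2-one | O=C1OC(Cl)=C(Cl)O1
F7 | step 1 | rac-cis-3a,7a-dichloro-5-methyl-3a,4,7,7a-tetrahydro-1,3-benzodioxol-2-one | CC1=CC[C@@]2(Cl)OC(=O)O[C@@]2(Cl)C1
F8 | step 4 | 1,2-dimethoxy-4-methylbenzene | COc1ccc(C)cc1OC
F9 | step 4 | 1,2,4-tribromo-5,6-dimethoxy-3-methylbenzene | COc1c(OC)c(Br)c(Br)c(C)c1Br
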